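**Target 20:** (3R)-8-hydroxy-3-[(6S)-6-hydroxyundecyl]-6-methoxy-3,4-dihydro-1H-isochromen-1-one. Core atoms carry isochromanone numbers (C1 carbonyl, O2, C3, C4 methylene, C4a, C5–C8, C8a); side-chain atoms are primed (C1' on C3, carbinol C6').

## The problem

Target 20 is a 3,4-dihydroisocoumarin: arene ring A is fused through C4a and C8a to the six-membered lactone ring B, and C3 carries an unbranched eleven-carbon chain with a secondary carbinol at C6'. The ring system is small; the work lies in placing four substituents on ring A in a 1,2,3,5 pattern (C4 at C4a, the C1 carboxyl at C8a, oxygen at C8 and C6) and in joining this arene to a long chain convergently. The two stereocenters, C3 (R) and C6' (S), are separated by five methylene groups, so neither can control the other. An epimer at either would be nearly inseparable from 20, so each center is best taken from an enantiopure building block whose C–O bond is never broken. The two phenolic oxygens must be told apart: C8 is a free phenol hydrogen-bonded to the lactone carbonyl, C6 is a methyl ether. The lactone, the phenol and the carbinol do not survive organometallic reagents or strong base, so all carbanion chemistry must precede ring B and the final unmasking must be mild. The enabling feature is that C4a and C8a are neighbouring carbons of ring A: C4a carries a carbon best introduced as a nucleophile (C4, itself β to the C3 oxygen), C8a carries one best introduced as an electrophile (the C1 carboxyl), and C8a lies beside the C8 oxygen. That is the pattern left when a carbanion and then CO2 add across a 3-alkoxy aryne.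

## Retrosynthesis

**20 ⇒ 19.** The C8 phenol is traced back to its methyl ether, giving dimethyl ether 19. Aryne chemistry needs both ring oxygens as inert ethers. Differentiating them at the start would need two different O-protecting groups and a longer arene synthesis; at the end, only the C8 methoxy group is peri to the lactone carbonyl and can be cleaved by a chelating Lewis acid. The forward step must select between two aryl methyl ethers and tolerate the free C6' carbinol.

**19 ⇒ 17.** The C1–O2 ester bond of ring B is cut and the C6' oxygen is silylated, giving hydroxy acid 17. A lactone cannot coexist with organolithiums, whereas a lithium carboxylate can. A tert-butyldimethylsilyl ether is chosen so that one acid treatment closes ring B and frees the carbinol. Lactonisation is an acyl substitution, so the C3–O bond and the C3 configuration are untouched.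

**17 ⇒ 9 + 11 + 12.** The C4a–C4 and C8a–C1 bonds are cut together, leading to chlorohydrin 9, dihaloarene 11 and carbon dioxide 12, joined through aryne 15.
- *Neighbouring cuts.* Cutting C3–C4 (benzylic anion plus aldehyde) would create C3 in the coupling with no control from the distant C6'. Cutting only C4a–C4 (aryl metal plus epoxide) keeps the stereochemistry but needs a separate halogenation and carboxylation at C8a.
- *Simplification.* 9 holds the whole chain and both stereocenters, 11 is one step from a purchased arene, and 12 is a gas.
- *Demands on the forward step.* The β-oxido alkyllithium 13 made from 9 is stable only in the cold, so the aryne must be released in the cold.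
- *Design answers.* Chloride is used as the leaving group on the arene, because an ortho-chloro aryllithium flanked by a methoxy group (14) can be held at −78 °C yet loses its halide at lower temperature than a fluoro analogue. The bromine–lithium exchange on 11 is done beforehand in a separate flask with t-BuLi, so that neither 13 nor adduct 16 meets an aryl bromide.
- *Regiocontrol.* The C8 methoxy group must send the carbanion to C4a and the charge to C8a.

**11 ⇒ 10.** The C–Br bond is cut, giving purchased 1-chloro-3,5-dimethoxybenzene 10. Bromine marks the one carbon that must carry lithium and sits between chlorine and a methoxy group. Electrophilic bromination is expected there (para to the second methoxy group) in preference to the doubly flanked carbon between the two methoxy groups.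

**9 ⇒ 6 + 7.** The C1'–C2' bond is cut. (R)-Epichlorohydrin 7 supplies C4, C3 and C1' with the C3 oxygen and the chlorine that later becomes lithium; bromide 6 supplies C2'–C11'. This puts C3 in place from an inexpensive enantiopure three-carbon unit with no asymmetric reaction. The forward step must attack the epoxide CH2 of 7 and not its C–Cl carbon.

**6 ⇒ 5 ⇒ 3 ⇒ 2 ⇒ 1.** Bromide 6 comes from alcohol 5 and 5 from alkene 3 by hydroboration. The C4'–C5' bond of 2 is cut to (S)-1,2-epoxyheptane 1 and an allyl Grignard reagent. The allyl group is a three-carbon nucleophile whose alkene is a latent primary bromide; a three-carbon Grignard reagent already bearing a halide would cyclise to cyclopropane. C6' is taken unchanged from 1.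

## Roads not taken

**Alternative 1:** Ring A is built from an open chain; the cut is the C4a–C8a bond.
- *Key step.* Triethylamine makes the dioxinone α-carbon of 6-[(6R,12S)-6,12-bis(tert-butyldimethylsilyloxy)-2,4-dioxoheptadecyl]-2,2-dimethyl-4H-1,3-dioxin-4-one A1 condense with its C4a ketone. Dehydration then gives the arene 5-[(2R,8S)-2,8-bis(tert-butyldimethylsilyloxy)tridecyl]-7-hydroxy-2,2-dimethyl-4H-1,3-benzodioxin-4-one A2 as the product of the key step.
- *Merits.* The substitution pattern of ring A is written into the chain of A1, so no regiochemical question arises. In A2 the two phenolic oxygens emerge differentiated: C6 is free for methylation and C8 is released when the C3 hydroxyl lactonises onto the dioxinone carbonyl, so no demethylation is needed. The reaction type is established.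
- *Weak points.* A1 is a sensitive polycarbonyl compound that needs several Claisen-type acylations. Its C3 silyloxy group sits β to the C4a ketone, so the base that triggers the aldol can also expel silanolate and erase the C3 stereocenter before A2 is reached. The route is longer.
- *Comparison.* Alternative 1 is better in precedent and in how it differentiates the phenols. The chosen plan offers a purchased ring A, two flanking C–C bonds made in one operation from stable fragments, and a C3 center that is never β to a ketone.

**Alternative 2:** The cuts are C3–C1' and C1–O2.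
- *Key step.* With Ti(OiPr)4 and a chiral bis-sulfonamide ligand, the aldehyde methyl 2,4-dimethoxy-6-(2-oxoethyl)benzoate A3 accepts the long alkyl group of ethyl[(6S)-6-(triisopropylsilyloxy)undecyl]zinc A4 at its aldehyde carbon. The alkoxide then closes onto the ortho ester to give (3R)-6,8-dimethoxy-3-[(6S)-6-(triisopropylsilyloxy)undecyl]-3,4-dihydro-1H-isochromen-1-one A5 directly.
- *Merits.* C3 is set by a catalyst, ring B of A5 closes in the same step, the route is convergent and the reaction type is known.
- *Weak points.* A3 is an enolisable arylacetaldehyde on an electron-rich ring with an ortho ester, prone to self-condensation and to cyclisation through its enol. The mixed zinc reagent A4 can transfer ethyl in competition with the long chain. Catalyst control at C3 is never absolute, and the (3S) product would be an epimer that can hardly be separated.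
- *Comparison.* Its key step carries less methodological risk than the chosen one and its length is similar. The chosen plan sets against this a C3 center of full fidelity taken from 7 and the absence of the fragile aldehyde.

**Alternative 3:** Ring A is made by a [4+2] cycloaddition; the cuts are C8–C8a and C4a–C5.
- *Key step.* Heating 1,3-dimethoxy-1-(trimethylsilyloxy)buta-1,3-diene A6 with methyl (5R,11S)-5,11-bis(tert-butyldimethylsilyloxy)hexadec-2-ynoate A7, followed by loss of methanol and of the silyl group, gives methyl 2-[(2R,8S)-2,8-bis(tert-butyldimethylsilyloxy)tridecyl]-6-hydroxy-4-methoxybenzoate A8 as the product of the key step.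
- *Merits.* A8 already has the free C8 phenol and the C6 methyl ether, so the selective demethylation disappears. No cryogenic organolithium work and no new method are needed. In these respects it is at least as good as the chosen plan.
- *Weak points.* A7 is a β-alkyl ynoate, a hindered and weak dienophile that needs prolonged heating, under which the ketene-acetal diene A6 decomposes. The propargylic methylene next to the C3 silyloxy carbon can isomerise to an allenoate. A7 is a fragment-specific intermediate of several steps.
- *Comparison.* The chosen plan sets against it partners that react far below 0 °C, a stable purchased arene in place of a labile diene, and the formation of both ring A substituents in one flask.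

Key step: step 7

Assumption: epoxides 1 and 7 are used as purchased, enantiomerically pure materials; no later step breaks their stereogenic C–O bonds, so the stereochemical purity of 20 equals theirs.

## Route

Step 1
Reactants: 1 (2S)-2-pentyloxirane [(S)-1,2-epoxyheptane]
Product: 2 (5S)-dec-1-en-5-ol
Conditions: allylMgBr (1.3 equiv), CuI (5 mol%), THF, −40 → 0 °C; aq. NH4Cl
Reagents that add atoms: allylmagnesium bromide, C=CC[Mg]Br
Why: Copper-catalysed Grignard opening of a terminal epoxide at its unsubstituted carbon (SN2); the stereogenic C–O bond is not touched, so the (S) center of 1 becomes C6' unchanged.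

Step 2
Reactants: 2 (5S)-dec-1-en-5-ol
Product: 3 tert-butyl{[(5S)-dec-1-en-5-yl]oxy}dimethylsilane
Conditions: TBSCl (1.3 equiv), imidazole (2.5 equiv), DMF, rt
Reagents that add atoms: tert-butyldimethylsilyl chloride, CC(C)(C)[Si](C)(C)Cl
Why: Standard silylation of a secondary alcohol; the silyl ether should tolerate the Grignard, alkyllithium and radical-anion conditions ahead and is removable by the acid of step 8.

Step 3
Reactants: 3 tert-butyl{[(5S)-dec-1-en-5-yl]oxy}dimethylsilane
Product: 5 (5S)-5-(tert-butyldimethylsilyloxy)decan-1-ol, via B-alkyl-9-BBN adduct 4 (not isolated)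
Conditions: 9-BBN (1.3 equiv), THF, 0 °C → rt; then 3 M NaOH, 30% H2O2, 0 °C → rt
Reagents that add atoms: hydrogen peroxide, OO
Why: Anti-Markovnikov hydroboration–oxidation; the bulky dialkylborane places boron on the terminal carbon of the monosubstituted alkene and oxidation gives the primary alcohol.

Step 4
Reactants: 5 (5S)-5-(tert-butyldimethylsilyloxy)decan-1-ol
Product: 6 (5S)-1-bromo-5-(tert-butyldimethylsilyloxy)decane
Conditions: CBr4 (1.3 equiv), PPh3 (1.4 equiv), CH2Cl2, 0 °C → rt
Reagents that add atoms: carbon tetrabromide, BrC(Br)(Br)Br
Why: Appel bromination of a primary alcohol under neutral conditions; the remote silyl ether and stereocenter are not affected.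

Step 5
Reactants: 6 (5S)-1-bromo-5-(tert-butyldimethylsilyloxy)decane; 7 (2R)-2-(chloromethyl)oxirane [(R)-epichlorohydrin]
Product: 9 (2R,8S)-8-(tert-butyldimethylsilyloxy)-1-chlorotridecan-2-ol, via alkylmagnesium bromide 8 (not isolated)
Conditions: Mg, BrCH2CH2Br (cat.), THF, 40 °C; then CuI (10 mol%), 7 (1.2 equiv), THF, −40 → −20 °C; aq. NH4Cl at −20 °C
Reagents that add atoms: none
Why: Copper-catalysed Grignard opening of epichlorohydrin at the epoxide CH2, which is faster than displacement of chloride; the stereogenic C–O bond stays intact, so (R)-7 gives the (2R) carbinol (future C3), and the cold quench keeps the chloro alkoxide from closing to an epoxide.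

Step 6
Reactants: 10 1-chloro-3,5-dimethoxybenzene
Product: 11 2-bromo-1-chloro-3,5-dimethoxybenzene
Conditions: NBS (1.0 equiv), MeCN, 0 °C → rt
Reagents that add atoms: N-bromosuccinimide, O=C1CCC(=O)N1Br
Why: Electrophilic aromatic bromination; the carbon para to one methoxy group and ortho to the other is expected to react in preference to the doubly flanked carbon between the two methoxy groups, as is general for 1-substituted 3,5-dimethoxybenzenes.

Step 7
Reactants: 9 (2R,8S)-8-(tert-butyldimethylsilyloxy)-1-chlorotridecan-2-ol; 11 2-bromo-1-chloro-3,5-dimethoxybenzene; 12 carbon dioxide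
Product: 17 2-[(2R,8S)-8-(tert-butyldimethylsilyloxy)-2-hydroxytridecyl]-4,6-dimethoxybenzoic acid, via beta-oxido alkyllithium 13 (not isolated), via chloroaryllithium 14 (not isolated), via 3,5-dimethoxybenzyne 15 (not isolated), via dilithiated adduct 16 (not isolated)
Conditions: (a) 9, n-BuLi (1.0 equiv), THF, −78 °C; LiC10H8 (lithium naphthalenide, 2.05 equiv), −78 °C; (b) 11 (1.2 equiv), t-BuLi (2.4 equiv), THF, −78 °C; (c) b into a at −78 °C, then slowly to −55 °C; (d) CO2 (12), −78 → 0 °C; 0.5 M HCl to pH 3, 0 °C
Reagents that add atoms: none
Why: Proposed new method: deprotonation of 9 and two-electron reduction of its C–Cl bond by LiC10H8 at −78 °C should give the β-oxido alkyllithium 13, whose oxide is too poor a leaving group to be expelled in the cold, while in a second flask t-BuLi converts 11 into aryllithium 14 (the second equivalent destroys t-BuBr), so that no aryl bromide is left to exchange with 13 or with the product aryllithium. On gentle warming of the combined solutions 14 should lose LiCl to aryne 15, whose C8 methoxy group polarises and distorts the triple bond so that the primary carbanion of 13 adds at the remote carbon C4a and the charge settles at C8a, beside the C–O bond and held by its oxygen; the C6 methoxy group is too remote to reverse this. Aryllithium 16 is then the only carbon nucleophile left and is carboxylated by 12 at C8a, so the C4a–C4 and C8a–C1 bonds form in one flask. The closest known reaction types are the three-component coupling of haloarene-derived 3-alkoxyarynes with Grignard or alkyllithium reagents and CO2, and the trapping of chlorohydrin-derived β-oxido alkyllithiums by carbonyl electrophiles; their combination is new. Chloride replaces fluoride as leaving group because ortho-chloro aryllithiums release the aryne at lower temperature, nearer the range in which 13 persists. No ring closes and no stereocenter is formed: C3 comes unchanged from 7 because its C–O bond is never broken. The step needs regioselective addition to the unsymmetrical aryne, secured by the C8 methoxy group, and C- over O-attack of 13, secured by the far higher nucleophilicity of the C–Li bond. Any silyl lactone 18 formed on acidification is the intermediate of step 8 and does no harm.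

Step 8
Reactants: 17 2-[(2R,8S)-8-(tert-butyldimethylsilyloxy)-2-hydroxytridecyl]-4,6-dimethoxybenzoic acid
Product: 19 (3R)-3-[(6S)-6-hydroxyundecyl]-6,8-dimethoxy-3,4-dihydro-1H-isochromen-1-one, via silyl lactone 18 (not isolated)
Conditions: p-TsOH·H2O (0.2 equiv), CH2Cl2, rt; then MeOH, rt
Reagents that add atoms: none
Why: Acid-catalysed lactonisation (acyl substitution by the C3 hydroxyl, C3–O bond intact) closes ring B, and the same acid in methanol then solvolyses the secondary silyl ether; the benzo-fused six-membered lactone is the thermodynamic resting point.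

Step 9
Reactants: 19 (3R)-3-[(6S)-6-hydroxyundecyl]-6,8-dimethoxy-3,4-dihydro-1H-isochromen-1-one
Product: 20 (3R)-8-hydroxy-3-[(6S)-6-hydroxyundecyl]-6-methoxy-3,4-dihydro-1H-isochromen-1-one
Conditions: BCl3 (1 M in CH2Cl2, 3.0 equiv), CH2Cl2, −78 → 0 °C; then H2O
Reagents that add atoms: none
Why: Chelation-controlled aryl methyl ether cleavage: BCl3 is held between the lactone carbonyl and the peri C8 methoxy oxygen and chloride removes only that methyl group, the C6 methoxy group lacking this activation; the C6' hydroxyl is tied up as a borate ester and is set free on aqueous work-up.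

## Compound list

1 | (2S)-2-pentyloxirane [(S)-1,2-epoxyheptane] | CCCCC[C@H]1CO1 | starting material
2 | (5S)-dec-1-en-5-ol | CCCCC[C@H](O)CCC=C | intermediate
3 | tert-butyl{[(5S)-dec-1-en-5-yl]oxy}dimethylsilane | CCCCC[C@H](O[Si](C)(C)C(C)(C)C)CCC=C | intermediate
4 | 9-[(5R)-5-(tert-butyldimethylsilyloxy)decyl]-9-borabicyclo[3.3.1]nonane (not isolated; same spatial arrangement as in 3, the descriptor changes only because the boron-bearing branch ranks below pentyl) | CCCCC[C@H](O[Si](C)(C)C(C)(C)C)CCCCB1C2CCCC1CCC2 | intermediate
5 | (5S)-5-(tert-butyldimethylsilyloxy)decan-1-ol | CCCCC[C@H](O[Si](C)(C)C(C)(C)C)CCCCO | intermediate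
6 | (5S)-1-bromo-5-(tert-butyldimethylsilyloxy)decane | CCCCC[C@H](O[Si](C)(C)C(C)(C)C)CCCCBr | intermediate
7 | (2R)-2-(chloromethyl)oxirane [(R)-epichlorohydrin] | ClC[C@H]1CO1 | starting material
8 | [(5S)-5-(tert-butyldimethylsilyloxy)decyl]magnesium bromide (not isolated) | CCCCC[C@H](O[Si](C)(C)C(C)(C)C)CCCC[Mg]Br | intermediate
9 | (2R,8S)-8-(tert-butyldimethylsilyloxy)-1-chlorotridecan-2-ol | CCCCC[C@H](O[Si](C)(C)C(C)(C)C)CCCCC[C@@H](O)CCl | intermediate
10 | 1-chloro-3,5-dimethoxybenzene | COc1cc(Cl)cc(OC)c1 | starting material
11 | 2-bromo-1-chloro-3,5-dimethoxybenzene | COc1cc(Cl)c(Br)c(OC)c1 | intermediate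
12 | carbon dioxide | O=C=O | starting material
13 | lithium (2S,8S)-8-(tert-butyldimethylsilyloxy)-1-lithiotridecan-2-olate (not isolated; O,C-dilithiated 9 with the spatial arrangement of 9, the C2 descriptor changes only because CH2Li ranks below the chain) | CCCCC[C@H](O[Si](C)(C)C(C)(C)C)CCCCC[C@@H](O[Li])C[Li] | intermediate
14 | (2-chloro-4,6-dimethoxyphenyl)lithium (not isolated) | [Li]c1c(Cl)cc(OC)cc1OC | intermediate
15 | 3,5-dimethoxybenzyne [1,2-didehydro-3,5-dimethoxybenzene] (not isolated) | COC1=CC(OC)=CC#C1 | intermediate
16 | lithium (2R,8S)-8-(tert-butyldimethylsilyloxy)-1-(2-lithio-3,5-dimethoxyphenyl)tridecan-2-olate (not isolated) | CCCCC[C@H](O[Si](C)(C)C(C)(C)C)CCCCC[C@@H](O[Li])Cc1cc(OC)cc(OC)c1[Li] | intermediate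
17 | 2-[(2R,8S)-8-(tert-butyldimethylsilyloxy)-2-hydroxytridecyl]-4,6-dimethoxybenzoic acid | CCCCC[C@H](O[Si](C)(C)C(C)(C)C)CCCCC[C@@H](O)Cc1cc(OC)cc(OC)c1C(=O)O | intermediate
18 | (3R)-3-[(6S)-6-(tert-butyldimethylsilyloxy)undecyl]-6,8-dimethoxy-3,4-dihydro-1H-isochromen-1-one (not isolated) | CCCCC[C@H](O[Si](C)(C)C(C)(C)C)CCCCC[C@@H]1Cc2cc(OC)cc(OC)c2C(=O)O1 | intermediate
19 | (3R)-3-[(6S)-6-hydroxyundecyl]-6,8-dimethoxy-3,4-dihydro-1H-isochromen-1-one | CCCCC[C@H](O)CCCCC[C@@H]1Cc2cc(OC)cc(OC)c2C(=O)O1 | intermediate
20 | (3R)-8-hydroxy-3-[(6S)-6-hydroxyundecyl]-6-methoxy-3,4-dihydro-1H-isochromen-1-one | CCCCC[C@H](O)CCCCC[C@@H]1Cc2cc(OC)cc(O)c2C(=O)O1 | target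

## Step count and least certain steps

Total: 9 steps. Longest linear sequence: 8 steps (steps 1–5 and 7–9); step 6 is a one-step branch.

**Step 7 (key step).** Most likely to fail is the timing: 13 may lose lithium oxide by β-elimination to a terminal alkene before 14 has released the aryne, because the two events have different temperature demands. Second, arynes discriminate little among organolithiums, so 15 may be consumed by 14 or by adduct 16 once 13 runs low. The fallback gives up the one-flask difunctionalisation and forms the two bonds by known polar chemistry. Chlorohydrin 9 is closed with K2CO3 in MeOH to (2R)-2-[(6S)-6-(tert-butyldimethylsilyloxy)undecyl]oxirane F1. (3,5-Dimethoxyphenyl)magnesium bromide F2, made from purchased 1-bromo-3,5-dimethoxybenzene and Mg in THF, opens F1 at its CH2 under CuI catalysis to (2R,8S)-8-(tert-butyldimethylsilyloxy)-1-(3,5-dimethoxyphenyl)tridecan-2-ol F3. NBS in MeCN brominates the ring carbon between side chain and methoxy group to give (2R,8S)-1-(2-bromo-3,5-dimethoxyphenyl)-8-(tert-butyldimethylsilyloxy)tridecan-2-ol F4. n-BuLi (2.1 equiv, THF, −78 °C) then removes the hydroxyl proton and exchanges bromine for lithium, which is compound 16; CO2 and acid give 17 as in step 7. The fallback sets out from 9 and returns at 16.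

**Step 6.** Positional selectivity of the bromination may be incomplete (attack between the two methoxy groups, or double bromination), because the halogen favours its para position while the methoxy groups favour the desired one. The fallback replaces electrophilic substitution by deprotonation. LiTMP (lithium 2,2,6,6-tetramethylpiperidide, LiNC9H18) in THF at −78 °C should remove the most acidic ring proton of 10, the one beside chlorine, since amide bases metalate next to halogen and not between two methoxy groups. This gives 14, and quenching with BrCl2C–CCl2Br gives 11. It sets out from 10, passes through 14, returns at 11, and makes no compound outside the list.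

**Step 5.** Wurtz homocoupling while the functionalised Grignard reagent 8 forms, and consumption of 8 by attack at the C–Cl carbon or at an epoxide formed by premature ring closure, would waste the five-step fragment. The fallback assembles 9 convergently by olefin metathesis, using only inexpensive Grignard reagents in excess. Epoxide 1 is opened with vinylmagnesium bromide and CuI to (4S)-non-1-en-4-ol F5, which is silylated (TBSCl, imidazole) to tert-butyldimethyl{[(4S)-non-1-en-4-yl]oxy}silane F6. Epoxide 7 is opened with allylmagnesium bromide and CuI to (2R)-1-chlorohex-5-en-2-ol F7. Cross-metathesis of F6 with excess F7 (second-generation Grubbs catalyst, CH2Cl2, 40 °C) gives (2R,5E,8S)-8-(tert-butyldimethylsilyloxy)-1-chlorotridec-5-en-2-ol F8 (the alkene geometry is immaterial). Hydrogenation (H2, PtO2, EtOAc) gives 9. The fallback sets out from 1 and 7 and returns at 9.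

**Step 9.** Site selectivity may be lost (second demethylation at C6 on warming with excess BCl3), or the borate-bound C6' carbinol may be converted to a chloride or alkene. The fallback keeps the carbinol masked during the Lewis-acid step. Step 8 is stopped after its CH2Cl2 stage and 18 is isolated. BCl3 (CH2Cl2, −78 °C) gives (3R)-3-[(6S)-6-(tert-butyldimethylsilyloxy)undecyl]-8-hydroxy-6-methoxy-3,4-dihydro-1H-isochromen-1-one F9, and HF·pyridine in THF removes the silyl group to give 20. It sets out from 18 and arrives at 20.

## Further compounds

F1 | step 7 | (2R)-2-[(6S)-6-(tert-butyldimethylsilyloxy)undecyl]oxirane | CCCCC[C@H](O[Si](C)(C)C(C)(C)C)CCCCC[C@@H]1CO1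
F2 | step 7 | (3,5-dimethoxyphenyl)magnesium bromide | COc1cc([Mg]Br)cc(OC)c1
F3 | step 7 | (2R,8S)-8-(tert-butyldimethylsilyloxy)-1-(3,5-dimethoxyphenyl)tridecan-2-ol | CCCCC[C@H](O[Si](C)(C)C(C)(C)C)CCCCC[C@@H](O)Cc1cc(OC)cc(OC)c1
F4 | step 7 | (2R,8S)-1-(2-bromo-3,5-dimethoxyphenyl)-8-(tert-butyldimethylsilyloxy)tridecan-2-ol | CCCCC[C@H](O[Si](C)(C)C(C)(C)C)CCCCC[C@@H](O)Cc1cc(OC)cc(OC)c1Br
F0 | step 6 | none | none
F5 | step 5 | (4S)-non-1-en-4-ol | CCCCC[C@H](O)CC=C
F6 | step 5 | tert-butyldimethyl{[(4S)-non-1-en-4-yl]oxy}silane | CCCCC[C@H](O[Si](C)(C)C(C)(C)C)CC=C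
F7 | step 5 | (2R)-1-chlorohex-5-en-2-ol | C=CCC[C@@H](O)CCl
F8 | step 5 | (2R,5E,8S)-8-(tert-butyldimethylsilyloxy)-1-chlorotridec-5-en-2-ol | CCCCC[C@H](O[Si](C)(C)C(C)(C)C)C/C=C/CC[C@@H](O)CCl
F9 | step 9 | (3R)-3-[(6S)-6-(tert-butyldimethylsilyloxy)undecyl]-8-hydroxy-6-methoxy-3,4-dihydro-1H-isochromen-1-one | CCCCC[C@H](O[Si](C)(C)C(C)(C)C)CCCCC[C@@H]1Cc2cc(OC)cc(O)c2C(=O)O1
A1 | alternative 1 | 6-[(6R,12S)-6,12-bis(tert-butyldimethylsilyloxy)-2,4-dioxoheptadecyl]-2,2-dimethyl-4H-1,3-dioxin-4-one | CCCCC[C@H](O[Si](C)(C)C(C)(C)C)CCCCC[C@@H](O[Si](C)(C)C(C)(C)C)CC(=O)CC(=O)CC1=CC(=O)OC(C)(C)O1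
A2 | alternative 1 | 5-[(2R,8S)-2,8-bis(tert-butyldimethylsilyloxy)tridecyl]-7-hydroxy-2,2-dimethyl-4H-1,3-benzodioxin-4-one | CCCCC[C@H](O[Si](C)(C)C(C)(C)C)CCCCC[C@@H](O[Si](C)(C)C(C)(C)C)Cc1cc(O)cc2OC(C)(C)OC(=O)c12
A3 | alternative 2 | methyl 2,4-dimethoxy-6-(2-oxoethyl)benzoate | COC(=O)c1c(OC)cc(OC)cc1CC=O
A4 | alternative 2 | ethyl[(6S)-6-(triisopropylsilyloxy)undecyl]zinc | CCCCC[C@H](O[Si](C(C)C)(C(C)C)C(C)C)CCCCC[Zn]CC
A5 | alternative 2 | (3R)-6,8-dimethoxy-3-[(6S)-6-(triisopropylsilyloxy)undecyl]-3,4-dihydro-1H-isochromen-1-one | CCCCC[C@H](O[Si](C(C)C)(C(C)C)C(C)C)CCCCC[C@@H]1Cc2cc(OC)cc(OC)c2C(=O)O1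
A6 | alternative 3 | 1,3-dimethoxy-1-(trimethylsilyloxy)buta-1,3-diene | COC(=C)C=C(OC)O[Si](C)(C)C
A7 | alternative 3 | methyl (5R,11S)-5,11-bis(tert-butyldimethylsilyloxy)hexadec-2-ynoate | CCCCC[C@H](O[Si](C)(C)C(C)(C)C)CCCCC[C@@H](O[Si](C)(C)C(C)(C)C)CC#CC(=O)OC
A8 | alternative 3 | methyl 2-[(2R,8S)-2,8-bis(tert-butyldimethylsilyloxy)tridecyl]-6-hydroxy-4-methoxybenzoate | CCCCC[C@H](O[Si](C)(C)C(C)(C)C)CCCCC[C@@H](O[Si](C)(C)C(C)(C)C)Cc1cc(OC)cc(O)c1C(=O)OC
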